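The plan traces the lone stereocentre, the C3 carbinol of the pyran ring in the 2,2-dimethylchroman, back to the C3=C4 double bond of a 2H-chromene. A chiral salen manganese oxo species adds oxygen across this ring-bound cis-alkene, which is conjugated to the benzene ring and shielded on one side by the C2 gem-dimethyl group; C3–O and C4–O form and the oxirane closes in one operation, fixing C3 as S, and benzylic C4–O hydrogenolysis then leaves the carbinol. The precursor is 8-acetyl-5,7-diacetoxy-2,2-dimethyl-2H-chromene, deactivated by its acetyl and acetoxy groups. Deacetylation, C5 MOM protection, Claisen–Schmidt condensation and acid unmasking finish the chalcone.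

Key step: step 3

Assumption: chroman numbering is used throughout (O1, C2 gem-dimethyl, C3, C4, benzene ring C4a–C8a), and the (S,S) salen complex is taken to give the 3S,4S oxide, as it does with simpler 2,2-dimethylchromenes.

Step 1
Reactants: 1 2,4,6-trihydroxyacetophenone; 2 3-methylbut-2-enal
Product: 4 8-acetyl-5,7-dihydroxy-2,2-dimethyl-2H-chromene, via o-quinone methide 3 (not isolated)
Conditions: pyridine, 110 °C; chromatography
Reagents that add atoms: none
Why: Pyridine-mediated Knoevenagel-type condensation at the ring carbon between two hydroxyls gives o-quinone methide 3, which closes by oxa-6π electrocyclisation onto the oxygen next to the acetyl group, the 6-acetyl isomer from closure onto the para oxygen being removed by chromatography.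

Step 2
Reactants: 4 8-acetyl-5,7-dihydroxy-2,2-dimethyl-2H-chromene
Product: 5 8-acetyl-5,7-diacetoxy-2,2-dimethyl-2H-chromene
Conditions: Ac2O, pyridine, DMAP (cat.), CH2Cl2, 0 °C to rt
Reagents that add atoms: acetic anhydride, CC(=O)OC(C)=O
Why: DMAP-catalysed O-acylation converts both phenols, including the hydrogen-bonded C7 hydroxyl, into acetates that lower the electron density of the benzene ring for the oxidation that follows.

Step 3
Reactants: 5 8-acetyl-5,7-diacetoxy-2,2-dimethyl-2H-chromene
Product: 6 (3S,4S)-8-acetyl-5,7-diacetoxy-3,4-epoxy-2,2-dimethylchroman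
Conditions: (S,S)-[N,N'-bis(3,5-di-tert-butylsalicylidene)-1,2-cyclohexanediaminato]MnCl (C36H52ClMnN2O2, trivalent manganese, 5 mol%), mCPBA, NMO, CH2Cl2, −78 °C
Reagents that add atoms: mCPBA (3-chloroperoxybenzoic acid), OOC(=O)c1cccc(Cl)c1
Why: mCPBA with NMO oxidises the trivalent manganese complex to a pentavalent manganese oxo species, which the chromene meets side-on over the diamine backbone; oxygen is passed to C3 first, giving a C4 benzylic radical (or in a concerted way), and collapse onto C4 closes the oxirane, a [2+1] oxygen-atom transfer of the Jacobsen–Katsuki type. The three-membered ring is thus closed by the second C–O bond (C4–O) on the face of the first, and because the alkene is held in the pyran ring the oxirane can only be cis-fused. C3 and C4 are both set by the twofold-symmetric (S,S) ligand, which selects the alkene face while the C2 gem-dimethyl group blocks the alternative trajectory, so the 3S,4S oxide is expected. The step needs face selectivity, chemoselectivity and a product that survives: the ligand and the fixed cis geometry secure the first, and C3=C4 is the only alkene. The anhydrous NMO-buffered peracid at −78 °C is chosen over aqueous hypochlorite because it spares the aryl acetates from hydrolysis and the methyl ketone from haloform-type chlorination, and Baeyer–Villiger oxidation does not compete at this temperature. The acetyl and acetoxy groups leave the arene too electron-poor for the benzylic C4–O bond to ionise.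

Step 4
Reactants: 6 (3S,4S)-8-acetyl-5,7-diacetoxy-3,4-epoxy-2,2-dimethylchroman
Product: 7 (3S)-8-acetyl-5,7-diacetoxy-3-hydroxy-2,2-dimethylchroman
Conditions: H2 (1 atm), 10% Pd/C, EtOAc, rt
Reagents that add atoms: none
Why: Heterogeneous hydrogenolysis cleaves only the benzylic C4–O bond of the aryl oxirane (C3–O is neopentyl-like and unactivated), so C4 becomes CH2 and the C3–O bond keeps its S configuration, while the di-ortho-substituted aryl ketone and the aryl acetates should not be reduced at 1 atm.

Step 5
Reactants: 7 (3S)-8-acetyl-5,7-diacetoxy-3-hydroxy-2,2-dimethylchroman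
Product: 8 (3S)-8-acetyl-3,5,7-trihydroxy-2,2-dimethylchroman
Conditions: K2CO3, MeOH, 0 °C to rt; aq. NH4Cl
Reagents that add atoms: none
Why: Base-mediated transesterification (methanolysis) of the two aryl acetates is much faster than any reaction of the ketone or the secondary alcohol and does not touch C3.

Step 6
Reactants: 8 (3S)-8-acetyl-3,5,7-trihydroxy-2,2-dimethylchroman
Product: 9 (3S)-8-acetyl-3,7-dihydroxy-5-(methoxymethoxy)-2,2-dimethylchroman
Conditions: MOMCl (1.1 equiv), K2CO3, acetone, 0 °C to rt
Reagents that add atoms: chloromethyl methyl ether (MOMCl), COCCl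
Why: Williamson-type O-alkylation under weak base takes the more acidic, non-chelated C5 phenoxide para to the acetyl group, while the C7 hydroxyl hydrogen-bonded to the ketone and the neutral C3 alcohol stay free.

Step 7
Reactants: 10 4-hydroxybenzaldehyde
Product: 11 4-(methoxymethoxy)benzaldehyde
Conditions: MOMCl, K2CO3, acetone, rt
Reagents that add atoms: chloromethyl methyl ether (MOMCl), COCCl
Why: Williamson-type O-alkylation masks the para hydroxyl, which as a phenoxide would deactivate the aldehyde in the base-mediated condensation.

Step 8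
Reactants: 9 (3S)-8-acetyl-3,7-dihydroxy-5-(methoxymethoxy)-2,2-dimethylchroman; 11 4-(methoxymethoxy)benzaldehyde
Product: 13 (E)-1-[(3S)-3,7-dihydroxy-5-(methoxymethoxy)-2,2-dimethylchroman-8-yl]-3-[4-(methoxymethoxy)phenyl]prop-2-en-1-one, via aldol adduct 12 (not isolated)
Conditions: KOH, EtOH/H2O, rt; then 1 M HCl to pH 6, 0 °C
Reagents that add atoms: none
Why: Claisen–Schmidt condensation, in which the methyl ketone enolate adds to the non-enolisable aldehyde to give aldol 12 and E1cB dehydration gives the conjugated E-enone under thermodynamic control; the C7 phenoxide is tolerated as in standard 2'-hydroxychalcone syntheses and the C3 carbinol is not affected.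

Step 9
Reactants: 13 (E)-1-[(3S)-3,7-dihydroxy-5-(methoxymethoxy)-2,2-dimethylchroman-8-yl]-3-[4-(methoxymethoxy)phenyl]prop-2-en-1-one
Product: 14 (E)-1-[(3S)-3,5,7-trihydroxy-2,2-dimethylchroman-8-yl]-3-(4-hydroxyphenyl)prop-2-en-1-one (CNP0326757.1)
Conditions: 3 M HCl, MeOH, rt
Reagents that add atoms: none
Why: Acid-catalysed acetal methanolysis removes both aryl MOM ethers at room temperature, mild enough to keep the E-enone, the tertiary aryl ether O1–C2 and the C3 carbinol intact provided the reaction is stopped before the C7 hydroxyl adds to the enone.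

Compound list
1 | 2,4,6-trihydroxyacetophenone | CC(=O)c1c(O)cc(O)cc1O | starting material
2 | 3-methylbut-2-enal | CC(C)=CC=O | starting material
3 | 2-acetyl-3,5-dihydroxy-6-(3-methylbut-2-en-1-ylidene)cyclohexa-2,4-dien-1-one (o-quinone methide, not isolated) | CC(=O)C1=C(O)C=C(O)C(=CC=C(C)C)C1=O | intermediate
4 | 8-acetyl-5,7-dihydroxy-2,2-dimethyl-2H-chromene | CC1(C)Oc2c(C(C)=O)c(O)cc(O)c2C=C1 | intermediate
5 | 8-acetyl-5,7-diacetoxy-2,2-dimethyl-2H-chromene | CC1(C)Oc2c(C(C)=O)c(OC(C)=O)cc(OC(C)=O)c2C=C1 | intermediate
6 | (3S,4S)-8-acetyl-5,7-diacetoxy-3,4-epoxy-2,2-dimethylchroman | CC1(C)Oc2c(C(C)=O)c(OC(C)=O)cc(OC(C)=O)c2[C@@H]3O[C@H]13 | intermediate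
7 | (3S)-8-acetyl-5,7-diacetoxy-3-hydroxy-2,2-dimethylchroman | CC1(C)Oc2c(C(C)=O)c(OC(C)=O)cc(OC(C)=O)c2C[C@@H]1O | intermediate
8 | (3S)-8-acetyl-3,5,7-trihydroxy-2,2-dimethylchroman | CC1(C)Oc2c(C(C)=O)c(O)cc(O)c2C[C@@H]1O | intermediate
9 | (3S)-8-acetyl-3,7-dihydroxy-5-(methoxymethoxy)-2,2-dimethylchroman | CC1(C)Oc2c(C(C)=O)c(O)cc(OCOC)c2C[C@@H]1O | intermediate
10 | 4-hydroxybenzaldehyde | O=Cc1ccc(O)cc1 | starting material
11 | 4-(methoxymethoxy)benzaldehyde | COCOc1ccc(C=O)cc1 | intermediate
12 | 3-hydroxy-1-[(3S)-3,7-dihydroxy-5-(methoxymethoxy)-2,2-dimethylchroman-8-yl]-3-[4-(methoxymethoxy)phenyl]propan-1-one (aldol adduct, both carbinol epimers, not isolated) | CC1(C)Oc2c(C(=O)CC(O)c3ccc(OCOC)cc3)c(O)cc(OCOC)c2C[C@@H]1O | intermediate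
13 | (E)-1-[(3S)-3,7-dihydroxy-5-(methoxymethoxy)-2,2-dimethylchroman-8-yl]-3-[4-(methoxymethoxy)phenyl]prop-2-en-1-one | CC1(C)Oc2c(C(=O)/C=C/c3ccc(OCOC)cc3)c(O)cc(OCOC)c2C[C@@H]1O | intermediate
14 | (E)-1-[(3S)-3,5,7-trihydroxy-2,2-dimethylchroman-8-yl]-3-(4-hydroxyphenyl)prop-2-en-1-one | CC1(C)Oc2c(C(=O)/C=C/c3ccc(O)cc3)c(O)cc(O)c2C[C@@H]1O | target

Total step count: 9. Longest linear sequence: 8 (steps 1–6, 8 and 9, from 1).

Steps most likely to fail

Step 3. Enantioface discrimination may be incomplete, because the C5 acetoxy group sits peri to C4 and the alkene is hindered and electron-poor, so oxygen transfer may be slow relative to the unselective background. The fallback replaces catalyst control by separation of covalent diastereomers. It sets out from alcohol 7 of insufficient enantiomeric purity, which is acylated with (1S)-(−)-camphanic chloride (pyridine, DMAP, CH2Cl2) to give (3S)-8-acetyl-5,7-diacetoxy-2,2-dimethylchroman-3-yl (1S,4R)-camphanate F1. This is freed from its 3R diastereomer by crystallisation or chromatography. K2CO3 in MeOH then removes the camphanoyl group and both acetyl groups in one operation, and the route is rejoined at triol 8.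

Step 4. Chemoselectivity at the oxirane may be lost: isomerisation on the metal surface to the C3 ketone (Meinwald-type rearrangement), or sluggish C4–O cleavage on the electron-poor ring with competing reduction of the aryl ketone. The fallback swaps hydrogenolysis for ionic opening followed by radical reduction. It sets out from epoxide 6, which LiBr and AcOH in THF should open at the benzylic carbon with inversion to give trans-(3R,4R)-8-acetyl-5,7-diacetoxy-4-bromo-3-hydroxy-2,2-dimethylchroman F2. The C3–O bond is spatially unchanged; its descriptor changes only because bromine raises the priority of C4. Bu3SnH and AIBN in toluene at 80 °C then replace bromine by hydrogen, and the route is rejoined at alcohol 7.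

Step 1. Regiocontrol of the ring closure may be poor, with closure onto the para oxygen and a second annulation on the remaining phenol. The fallback blocks the para oxygen first. It sets out from 1, which TsCl (1 equiv) and K2CO3 in acetone should sulfonylate at the most acidic, non-chelated hydroxyl to give 4-acetyl-3,5-dihydroxyphenyl 4-methylbenzenesulfonate F3. Condensation with 2 in pyridine at 110 °C can then close only onto an oxygen next to the acetyl group, giving 8-acetyl-7-hydroxy-2,2-dimethyl-2H-chromen-5-yl 4-methylbenzenesulfonate F4. KOH in MeOH/H2O at reflux cleaves the sulfonate, and the route is rejoined at chromene 4.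

Further compounds
F1 | step 3 | (3S)-8-acetyl-5,7-diacetoxy-2,2-dimethylchroman-3-yl (1S,4R)-camphanate | CC1(C)Oc2c(C(C)=O)c(OC(C)=O)cc(OC(C)=O)c2C[C@@H]1OC(=O)[C@@]12CC[C@@](C)(C(=O)O1)C2(C)C
F2 | step 4 | trans-(3R,4R)-8-acetyl-5,7-diacetoxy-4-bromo-3-hydroxy-2,2-dimethylchroman | CC1(C)Oc2c(C(C)=O)c(OC(C)=O)cc(OC(C)=O)c2[C@@H](Br)[C@@H]1O
F3 | step 1 | 4-acetyl-3,5-dihydroxyphenyl 4-methylbenzenesulfonate | CC(=O)c1c(O)cc(OS(=O)(=O)c2ccc(C)cc2)cc1O
F4 | step 1 | 8-acetyl-7-hydroxy-2,2-dimethyl-2H-chromen-5-yl 4-methylbenzenesulfonate | CC1(C)Oc2c(C(C)=O)c(O)cc(OS(=O)(=O)c3ccc(C)cc3)c2C=C1
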